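**Strategy.** Everything rests on cutting the C3–C4 bond of the oxolane ring (O, C1, C2, C3, C4). Its quaternary ether carbon C4 bears oxygen, a methyl group and the C5–C6 arm, so it is an acetoacetate masked as its O-alkyl enol ether, and C3 lies two carbons from the carbinol carbon C1. A primary C3 radical therefore closes onto C4 of an E-β-alkoxycrotonate held on the C1 oxygen: one operation makes C3–C4, closes the oxolane and sets C4 cis to C10. The precursor is the iodide of that crotonate, with O8 and O10 tied in a p-methoxybenzylidene acetal. Afterwards C6–C13 become an iodobutenolide that closes the ten-membered carbocycle at C7–C8.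

Key step: step 9

Numbering used: C1 oxolane CH–O; C2, C3 oxolane CH2; C4 oxolane C(CH3)–O; C5=C6 enol-lactone alkene; C7=C11 butenolide alkene; C8 CH–O-acyl; C9 CH2; C10 C(CH3)OH; C12 lactone C=O; C13 CH2OAc.

Remark on the carbon count: C1 and C10 each need a two-carbon arm (C2–C3 and C9–C8). A geraniol-derived diol would carry three carbons on the C10 side after cleavage of its distal alkene, so the arms are built from but-3-yn-1-ol (C1, C10, C9, C8) and ethylene oxide (C2, C3).

Assumptions: the ent-Shi ketone, silyl ether 16 and methyl (S)-2-methylglycidate are purchased. The acetal carbon of 10–21 is drawn as the expected all-equatorial epimer. C6 (compounds 18, 19, 21–24, 28, 30) and the allene axis of 20 are carried as mixtures; none of these elements survives into the target.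

**Step 1**
Reactants: 1 but-3-yn-1-ol
Product: 2 1-[(but-3-yn-1-yloxy)methyl]-4-methoxybenzene
Conditions: NaH, PMBCl, Bu4NI (cat.), THF/DMF, 0 °C → rt
Reagents that add atoms: 4-methoxybenzyl chloride, COc1ccc(CCl)cc1
Why: Williamson etherification of the primary alkoxide with a benzylic chloride is routine and leaves the terminal alkyne untouched.

**Step 2**
Reactants: 2 1-[(but-3-yn-1-yloxy)methyl]-4-methoxybenzene; 3 ethylene oxide
Product: 6 (3E)-6-[(4-methoxybenzyl)oxy]-4-methylhex-3-en-1-ol, via alkenylalane 4 (not isolated), via lithium aluminate 5 (not isolated)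
Conditions: AlMe3, Cp2ZrCl2 (cat.), CH2Cl2, 0 °C → rt; n-BuLi, THF, −78 °C; ethylene oxide, −78 → 0 °C; cold aq. HCl
Reagents that add atoms: trimethylaluminium, C[Al](C)C
Why: Negishi carboalumination adds CH3 and Al syn across the alkyne with Al on the terminal carbon, and the derived aluminate opens ethylene oxide with retention of alkene geometry, so the E-trisubstituted C1=C10 alkene with a two-carbon arm on each side should result.

**Step 3**
Reactants: 6 (3E)-6-[(4-methoxybenzyl)oxy]-4-methylhex-3-en-1-ol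
Product: 7 1-({[(3E)-6-chloro-3-methylhex-3-en-1-yl]oxy}methyl)-4-methoxybenzene
Conditions: PPh3, NCS, CH2Cl2, 0 °C → rt
Reagents that add atoms: N-chlorosuccinimide, O=C1CCC(=O)N1Cl
Why: Appel-type chlorination displaces the alkoxyphosphonium ion by SN2 at the primary carbon, and the chloride is chosen because it should survive Oxone, acid, DDQ and PMe3, which an iodide would not.

**Step 4**
Reactants: 7 1-({[(3E)-6-chloro-3-methylhex-3-en-1-yl]oxy}methyl)-4-methoxybenzene
Product: 8 (2S,3S)-3-(2-chloroethyl)-2-{2-[(4-methoxybenzyl)oxy]ethyl}-2-methyloxirane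
Conditions: ent-Shi ketone (1,2:4,5-di-O-isopropylidene-β-L-erythro-2,3-hexodiulo-2,6-pyranose, cat.), Oxone, K2CO3, Bu4NHSO4, MeCN/dimethoxymethane/aq. Na2B4O7 buffer, 0 °C
Reagents that add atoms: Oxone (potassium peroxymonosulfate), [K+].[O-]S(=O)(=O)OO
Why: Shi asymmetric epoxidation: the chiral dioxirane transfers oxygen to one face of the E-trisubstituted alkene through a spiro transition state, so C1 and C10 are set by reagent control as the (S,S)-epoxide.

**Step 5**
Reactants: 8 (2S,3S)-3-(2-chloroethyl)-2-{2-[(4-methoxybenzyl)oxy]ethyl}-2-methyloxirane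
Product: 9 (3R,4S)-6-chloro-1-[(4-methoxybenzyl)oxy]-3-methylhexane-3,4-diol
Conditions: HClO4 (cat.), THF/H2O, 0 °C
Reagents that add atoms: water, O
Why: Acid-catalysed epoxide hydrolysis: water opens the protonated epoxide at the tertiary carbon C10 with inversion while the C1–O bond is kept, which converts the trans-epoxide into the anti diol with C1 S and C10 R.

**Step 6**
Reactants: 9 (3R,4S)-6-chloro-1-[(4-methoxybenzyl)oxy]-3-methylhexane-3,4-diol
Product: 10 (1S)-3-chloro-1-[(2R,4R)-2-(4-methoxyphenyl)-4-methyl-1,3-dioxan-4-yl]propan-1-ol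
Conditions: DDQ, 4 Å molecular sieves, CH2Cl2, 0 °C
Reagents that add atoms: none
Why: Oxidative acetalisation: DDQ turns the PMB ether into an oxocarbenium ion that, without water, is trapped by the 1,3-related tertiary C10 hydroxyl in a six-membered ring (the C1 hydroxyl would need a seven-membered ring), leaving only the C1 hydroxyl free; the aryl group should end equatorial.

**Step 7**
Reactants: 10 (1S)-3-chloro-1-[(2R,4R)-2-(4-methoxyphenyl)-4-methyl-1,3-dioxan-4-yl]propan-1-ol; 11 ethyl but-2-ynoate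
Product: 12 ethyl (2E)-3-{(1S)-3-chloro-1-[(2R,4R)-2-(4-methoxyphenyl)-4-methyl-1,3-dioxan-4-yl]propoxy}but-2-enoate
Conditions: PMe3 (cat.), CH2Cl2, 0 °C → rt
Reagents that add atoms: none
Why: Phosphine-catalysed oxa-Michael addition: the phosphine–ynoate zwitterion deprotonates the C1 hydroxyl, the alkoxide adds to the β-carbon and loss of phosphine should give the thermodynamically preferred E-β-alkoxycrotonate, the acetal preventing any ketal formation by O10.

**Step 8**
Reactants: 12 ethyl (2E)-3-{(1S)-3-chloro-1-[(2R,4R)-2-(4-methoxyphenyl)-4-methyl-1,3-dioxan-4-yl]propoxy}but-2-enoate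
Product: 13 ethyl (2E)-3-{(1S)-3-iodo-1-[(2R,4R)-2-(4-methoxyphenyl)-4-methyl-1,3-dioxan-4-yl]propoxy}but-2-enoate
Conditions: NaI, butan-2-one, 80 °C
Reagents that add atoms: sodium iodide, [Na+].[I-]
Why: Finkelstein exchange (SN2 at the primary carbon, driven by precipitation of NaCl) installs the radical precursor only after every step that an alkyl iodide would not tolerate.

**Step 9**
Reactants: 13 ethyl (2E)-3-{(1S)-3-iodo-1-[(2R,4R)-2-(4-methoxyphenyl)-4-methyl-1,3-dioxan-4-yl]propoxy}but-2-enoate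
Product: 14 ethyl 2-{(2R,5S)-5-[(2R,4R)-2-(4-methoxyphenyl)-4-methyl-1,3-dioxan-4-yl]-2-methyloxolan-2-yl}acetate
Conditions: (Me3Si)3SiH (slow addition), Et3B/air, toluene (0.01 M), 0 °C → rt
Reagents that add atoms: none
Why: Iodine-atom abstraction from 13 by the silyl radical unmasks a primary radical at C3, which attacks the β-carbon C4 of the E-β-alkoxycrotonate, and the ester-stabilised C5 radical so formed is quenched by hydrogen transfer from the silane. The closest known reaction type is the radical cyclisation of β-alkoxyacrylates to cis-2,5-disubstituted oxolanes, here with an additional β-methyl group on the acceptor. The oxolane ring (O, C1, C2, C3, C4) is closed in the 5-exo-trig mode. C1 governs the new stereocentre C4: with the dioxanyl group pseudo-equatorial in a chair-like arrangement and the acceptor extended away from the C1–O bond, the C5–C6 arm should be delivered cis to C10 (C4 R). The step needs ring closure to outrun hydrogen transfer and 5-exo to beat 6-endo attack; the first is secured by the polarised acceptor together with a slow hydrogen donor at high dilution, the second because attack at C5 is polarity-mismatched for a nucleophilic alkyl radical.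

**Step 10**
Reactants: 14 ethyl 2-{(2R,5S)-5-[(2R,4R)-2-(4-methoxyphenyl)-4-methyl-1,3-dioxan-4-yl]-2-methyloxolan-2-yl}acetate
Product: 15 2-{(2R,5S)-5-[(2R,4R)-2-(4-methoxyphenyl)-4-methyl-1,3-dioxan-4-yl]-2-methyloxolan-2-yl}acetaldehyde
Conditions: DIBAL-H, CH2Cl2, −78 °C; Rochelle salt
Reagents that add atoms: none
Why: Partial ester reduction: at −78 °C the aluminium hemiacetal, held by chelation to the oxolane oxygen, should persist until work-up and release the C6 aldehyde, the acetal being inert at this temperature.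

**Step 11**
Reactants: 15 2-{(2R,5S)-5-[(2R,4R)-2-(4-methoxyphenyl)-4-methyl-1,3-dioxan-4-yl]-2-methyloxolan-2-yl}acetaldehyde; 16 tert-butyl(diphenyl)(prop-2-yn-1-yloxy)silane
Product: 19 5-{[tert-butyl(diphenyl)silyl]oxy}-1-{(2R,5S)-5-[(2R,4R)-2-(4-methoxyphenyl)-4-methyl-1,3-dioxan-4-yl]-2-methyloxolan-2-yl}pent-3-yn-2-yl methyl carbonate (C6 epimers), via lithium acetylide 17 (not isolated), via lithium alkoxide 18 (not isolated)
Conditions: 16, n-BuLi, THF, −78 °C; then 15; then ClCO2Me, −78 → 0 °C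
Reagents that add atoms: methyl chloroformate, COC(=O)Cl
Why: 1,2-addition of the lithium acetylide to the aldehyde and O-acylation of the alkoxide in the same flask give the propargylic carbonate (C7, C11, C13 installed); C6 forms as both epimers, which is harmless because C6 ends as an sp2 carbon.

**Step 12**
Reactants: 19 propargylic methyl carbonate
Product: 20 methyl 2-({[tert-butyl(diphenyl)silyl]oxy}methyl)-5-{(2R,5S)-5-[(2R,4R)-2-(4-methoxyphenyl)-4-methyl-1,3-dioxan-4-yl]-2-methyloxolan-2-yl}penta-2,3-dienoate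
Conditions: Pd(OAc)2 (cat.), PPh3, CO (5 bar), MeOH, 40 °C
Reagents that add atoms: carbon monoxide, [C-]#[O+]
Why: Palladium-catalysed carbonylation of a propargylic carbonate: zerovalent palladium ionises the carbonate in an SN2' sense to an allenylpalladium methoxide at C11, CO inserts and reductive elimination gives the 2,3-dienoate with C12 on C11 (the methoxy group stems from the carbonate, CO2 being lost).

**Step 13**
Reactants: 20 methyl 2,3-dienoate
Product: 21 3-({[tert-butyl(diphenyl)silyl]oxy}methyl)-4-iodo-5-({(2R,5S)-5-[(2R,4R)-2-(4-methoxyphenyl)-4-methyl-1,3-dioxan-4-yl]-2-methyloxolan-2-yl}methyl)furan-2(5H)-one (C6 epimers)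
Conditions: I2, NaHCO3, MeCN/H2O, rt
Reagents that add atoms: iodine, II; water, O
Why: Iodolactonisation of a 2,3-allenoate: iodine adds to the central allene carbon C7, the ester carbonyl oxygen closes on C6 and hydrolysis of the resulting dioxolenium ion releases methanol, giving the 4-iodobutenolide; bicarbonate keeps the acetal intact.

**Step 14**
Reactants: 21 iodobutenolide acetal
Product: 22 3-({[tert-butyl(diphenyl)silyl]oxy}methyl)-5-({(2R,5S)-5-[(2R)-2,4-dihydroxybutan-2-yl]-2-methyloxolan-2-yl}methyl)-4-iodofuran-2(5H)-one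
Conditions: AcOH/THF/H2O, rt
Reagents that add atoms: none
Why: Mild acid hydrolysis cleaves the p-methoxybenzylidene acetal, the most acid-labile group present, to the C8/C10 diol while the TBDPS ether and the lactone should persist.

**Step 15**
Reactants: 22 iodobutenolide diol
Product: 23 (3R)-3-hydroxy-3-{(2S,5R)-5-[(4-({[tert-butyl(diphenyl)silyl]oxy}methyl)-3-iodo-5-oxo-2,5-dihydrofuran-2-yl)methyl]-5-methyloxolan-2-yl}butanal
Conditions: TEMPO (cat.), PhI(OAc)2, CH2Cl2, rt
Reagents that add atoms: none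
Why: Oxoammonium (TEMPO) oxidation is selective for the primary C8 alcohol, cannot touch the tertiary C10 hydroxyl and stops at the aldehyde.

**Step 16**
Reactants: 23 iodobutenolide aldehyde
Product: 24 macrocyclic 8S alcohol (C7–C8 bond closed; C6–H butenolide; C8 and C10 hydroxyls free; C13 O-TBDPS; 1S,4R,8S,10R; C6 epimers)
Conditions: CrCl2, NiCl2 (cat.), DMSO, rt, slow addition at high dilution
Reagents that add atoms: none
Why: Intramolecular Nozaki–Hiyama–Kishi reaction: nickel inserts into the C7–I bond and hands the alkenyl group to chromium, which adds to the C8 aldehyde and closes the ten-membered carbocycle; C8 is set under substrate control, since chromium bound to the C10 alkoxide and the aldehyde oxygen forms a six-membered chelate and delivery of C7 through the C1-linked tether should place the new C8–O bond syn to C10–O (8S).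

**Step 17**
Reactants: 25 methyl (2S)-2-methyloxirane-2-carboxylate
Product: 27 (2S)-2-methyloxirane-2-carboxylic acid, via lithium carboxylate 26 (not isolated)
Conditions: LiOH, THF/H2O, 0 °C; then cold aq. HCl to pH 3, extraction
Reagents that add atoms: lithium hydroxide, [Li+].[OH-]
Why: Saponification (acyl substitution by hydroxide) followed by careful acidification gives the free acid; the quaternary stereocentre cannot epimerise and the epoxide tolerates cold dilute base and acid.

**Step 18**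
Reactants: 24 macrocyclic 8S alcohol; 27 (2S)-2-methyloxirane-2-carboxylic acid
Product: 28 C8 (2S)-2-methyloxirane-2-carboxylate of 24
Conditions: EDC·HCl, DMAP, CH2Cl2, 0 °C → rt
Reagents that add atoms: none
Why: Steglich esterification acylates the secondary allylic C8 hydroxyl with retention, the tertiary C10 hydroxyl being too hindered to compete.

**Step 19**
Reactants: 28 C8 ester
Product: 31 5E-ylidene butenolide with C10 O-TES and C13 O-TBDPS, via silyloxyfuran 29 (not isolated), via C6 bromide 30 (not isolated)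
Conditions: TESOTf, Et3N, CH2Cl2, −78 → 0 °C; NBS, THF, −78 °C; then DBU, −78 → 0 °C
Reagents that add atoms: triethylsilyl trifluoromethanesulfonate, CC[Si](CC)(CC)OS(=O)(=O)C(F)(F)F
Why: γ-Deprotonation and silylation give the aromatic 2-silyloxyfuran (the C10 hydroxyl is silylated as well), NBS brominates its 5-position C6 and dehydrobromination can only take a C5 hydrogen, so the C5=C6 alkene forms with the ring-enforced E geometry (C4 cis to C7) and both C6 epimers converge, as in known butenolide to 5-ylidenebutenolide conversions by bromination and dehydrobromination.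

**Step 20**
Reactants: 31 bis-silyl ylidene butenolide
Product: 32 13-O-deacetyl target (C10 and C13 hydroxyls free)
Conditions: HF·pyridine, pyridine, THF, 0 °C → rt
Reagents that add atoms: none
Why: Fluoride cleaves the primary TBDPS and tertiary TES ethers through Si–F bond formation, and pyridine buffering should protect the glycidate epoxide and the enol lactone.

**Step 21**
Reactants: 32 13-O-deacetyl target
Product: 33 CNP0142137.1
Conditions: Ac2O, pyridine, CH2Cl2, 0 °C
Reagents that add atoms: acetic anhydride, CC(=O)OC(C)=O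
Why: Acetylation without DMAP is selective for the primary C13 hydroxyl over the tertiary C10 hydroxyl and should give the target.

**Compound list**
1 | but-3-yn-1-ol | C#CCCO | starting material
2 | 1-[(but-3-yn-1-yloxy)methyl]-4-methoxybenzene | C#CCCOCc1ccc(OC)cc1 | intermediate
3 | ethylene oxide | C1CO1 | starting material
4 | dimethyl{(1E)-4-[(4-methoxybenzyl)oxy]-2-methylbut-1-en-1-yl}alane | C[Al](C)/C=C(\C)CCOCc1ccc(OC)cc1 | intermediate
5 | lithium butyl(dimethyl){(1E)-4-[(4-methoxybenzyl)oxy]-2-methylbut-1-en-1-yl}aluminate | [Li+].CCCC[Al-](C)(C)/C=C(\C)CCOCc1ccc(OC)cc1 | intermediate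
6 | (3E)-6-[(4-methoxybenzyl)oxy]-4-methylhex-3-en-1-ol | OCC/C=C(\C)CCOCc1ccc(OC)cc1 | intermediate
7 | 1-({[(3E)-6-chloro-3-methylhex-3-en-1-yl]oxy}methyl)-4-methoxybenzene | ClCC/C=C(\C)CCOCc1ccc(OC)cc1 | intermediate
8 | (2S,3S)-3-(2-chloroethyl)-2-{2-[(4-methoxybenzyl)oxy]ethyl}-2-methyloxirane | ClCC[C@@H]1O[C@@]1(C)CCOCc1ccc(OC)cc1 | intermediate
9 | (3R,4S)-6-chloro-1-[(4-methoxybenzyl)oxy]-3-methylhexane-3,4-diol | ClCC[C@H](O)[C@](C)(O)CCOCc1ccc(OC)cc1 | intermediate
10 | (1S)-3-chloro-1-[(2R,4R)-2-(4-methoxyphenyl)-4-methyl-1,3-dioxan-4-yl]propan-1-ol | ClCC[C@H](O)[C@@]1(C)CCO[C@@H](c2ccc(OC)cc2)O1 | intermediate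
11 | ethyl but-2-ynoate | CC#CC(=O)OCC | starting material
12 | ethyl (2E)-3-{(1S)-3-chloro-1-[(2R,4R)-2-(4-methoxyphenyl)-4-methyl-1,3-dioxan-4-yl]propoxy}but-2-enoate | CCOC(=O)/C=C(\C)O[C@@H](CCCl)[C@@]1(C)CCO[C@@H](c2ccc(OC)cc2)O1 | intermediate
13 | ethyl (2E)-3-{(1S)-3-iodo-1-[(2R,4R)-2-(4-methoxyphenyl)-4-methyl-1,3-dioxan-4-yl]propoxy}but-2-enoate | CCOC(=O)/C=C(\C)O[C@@H](CCI)[C@@]1(C)CCO[C@@H](c2ccc(OC)cc2)O1 | intermediate
14 | ethyl 2-{(2R,5S)-5-[(2R,4R)-2-(4-methoxyphenyl)-4-methyl-1,3-dioxan-4-yl]-2-methyloxolan-2-yl}acetate | CCOC(=O)C[C@@]1(C)CC[C@H](O1)[C@@]2(C)CCO[C@@H](c3ccc(OC)cc3)O2 | intermediate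
15 | 2-{(2R,5S)-5-[(2R,4R)-2-(4-methoxyphenyl)-4-methyl-1,3-dioxan-4-yl]-2-methyloxolan-2-yl}acetaldehyde | O=CC[C@@]1(C)CC[C@H](O1)[C@@]2(C)CCO[C@@H](c3ccc(OC)cc3)O2 | intermediate
16 | tert-butyl(diphenyl)(prop-2-yn-1-yloxy)silane | C#CCO[Si](c1ccccc1)(c1ccccc1)C(C)(C)C | starting material
17 | lithium acetylide of 16 | [Li]C#CCO[Si](c1ccccc1)(c1ccccc1)C(C)(C)C | intermediate
18 | lithium alkoxide of the C6 propargylic alcohol (C6 epimers) | [Li]OC(C[C@@]1(C)CC[C@H](O1)[C@@]2(C)CCO[C@@H](c3ccc(OC)cc3)O2)C#CCO[Si](c1ccccc1)(c1ccccc1)C(C)(C)C | intermediate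
19 | 5-{[tert-butyl(diphenyl)silyl]oxy}-1-{(2R,5S)-5-[(2R,4R)-2-(4-methoxyphenyl)-4-methyl-1,3-dioxan-4-yl]-2-methyloxolan-2-yl}pent-3-yn-2-yl methyl carbonate (C6 epimers) | COC(=O)OC(C[C@@]1(C)CC[C@H](O1)[C@@]2(C)CCO[C@@H](c3ccc(OC)cc3)O2)C#CCO[Si](c1ccccc1)(c1ccccc1)C(C)(C)C | intermediate
20 | methyl 2-({[tert-butyl(diphenyl)silyl]oxy}methyl)-5-{(2R,5S)-5-[(2R,4R)-2-(4-methoxyphenyl)-4-methyl-1,3-dioxan-4-yl]-2-methyloxolan-2-yl}penta-2,3-dienoate (allene axis mixed) | COC(=O)C(CO[Si](c1ccccc1)(c1ccccc1)C(C)(C)C)=C=CC[C@@]1(C)CC[C@H](O1)[C@@]2(C)CCO[C@@H](c3ccc(OC)cc3)O2 | intermediate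
21 | 3-({[tert-butyl(diphenyl)silyl]oxy}methyl)-4-iodo-5-({(2R,5S)-5-[(2R,4R)-2-(4-methoxyphenyl)-4-methyl-1,3-dioxan-4-yl]-2-methyloxolan-2-yl}methyl)furan-2(5H)-one (C6 epimers) | O=C1OC(C[C@@]2(C)CC[C@H](O2)[C@@]3(C)CCO[C@@H](c4ccc(OC)cc4)O3)C(I)=C1CO[Si](c1ccccc1)(c1ccccc1)C(C)(C)C | intermediate
22 | 3-({[tert-butyl(diphenyl)silyl]oxy}methyl)-5-({(2R,5S)-5-[(2R)-2,4-dihydroxybutan-2-yl]-2-methyloxolan-2-yl}methyl)-4-iodofuran-2(5H)-one (C6 epimers) | O=C1OC(C[C@@]2(C)CC[C@H](O2)[C@](C)(O)CCO)C(I)=C1CO[Si](c1ccccc1)(c1ccccc1)C(C)(C)C | intermediate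
23 | (3R)-3-hydroxy-3-{(2S,5R)-5-[(4-({[tert-butyl(diphenyl)silyl]oxy}methyl)-3-iodo-5-oxo-2,5-dihydrofuran-2-yl)methyl]-5-methyloxolan-2-yl}butanal (C6 epimers) | O=C1OC(C[C@@]2(C)CC[C@H](O2)[C@](C)(O)CC=O)C(I)=C1CO[Si](c1ccccc1)(c1ccccc1)C(C)(C)C | intermediate
24 | macrocyclic 8S alcohol: C6–H butenolide fused at C6–C7 to the ten-membered carbocycle, 1,4-oxolane bridge, C8 OH, C10 OH, C13 O-TBDPS (1S,4R,8S,10R; C6 epimers) | CC(C)(C)[Si](c1ccccc1)(c1ccccc1)OCC1=C2C(C[C@@]3(C)CC[C@H](O3)[C@](C)(O)C[C@@H]2O)OC1=O | intermediate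
25 | methyl (2S)-2-methyloxirane-2-carboxylate | COC(=O)[C@]1(C)CO1 | starting material
26 | lithium (2S)-2-methyloxirane-2-carboxylate | [Li+].[O-]C(=O)[C@]1(C)CO1 | intermediate
27 | (2S)-2-methyloxirane-2-carboxylic acid | OC(=O)[C@]1(C)CO1 | intermediate
28 | C8 (2S)-2-methyloxirane-2-carboxylate of 24 (C6 epimers) | CC(C)(C)[Si](c1ccccc1)(c1ccccc1)OCC1=C2C(C[C@@]3(C)CC[C@H](O3)[C@](C)(O)C[C@@H]2OC(=O)[C@]2(C)CO2)OC1=O | intermediate
29 | 2-(triethylsilyloxy)furan of 28 with C10 O-TES (furan carbons C12, C11, C7, C6) | CC[Si](CC)(CC)Oc1oc2C[C@@]3(C)CC[C@H](O3)[C@](C)(O[Si](CC)(CC)CC)C[C@H](OC(=O)[C@]4(C)CO4)c2c1CO[Si](c1ccccc1)(c1ccccc1)C(C)(C)C | intermediate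
30 | C6 bromide of 28 with C10 O-TES (C6 epimers) | CC(C)(C)[Si](c1ccccc1)(c1ccccc1)OCC1=C2C(Br)(C[C@@]3(C)CC[C@H](O3)[C@](C)(O[Si](CC)(CC)CC)C[C@@H]2OC(=O)[C@]2(C)CO2)OC1=O | intermediate
31 | 5E-ylidene butenolide with C10 O-TES and C13 O-TBDPS | CC(C)(C)[Si](c1ccccc1)(c1ccccc1)OCC1=C2/C(=C\[C@@]3(C)CC[C@H](O3)[C@](C)(O[Si](CC)(CC)CC)C[C@@H]2OC(=O)[C@]2(C)CO2)OC1=O | intermediate
32 | 13-O-deacetyl target (C10 and C13 hydroxyls free) | OCC1=C2/C(=C\[C@@]3(C)CC[C@H](O3)[C@](C)(O)C[C@@H]2OC(=O)[C@]2(C)CO2)OC1=O | intermediate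
33 | CNP0142137.1 | CC(=O)OCC1=C2/C(=C\[C@@]3(C)CC[C@H](O3)[C@](C)(O)C[C@@H]2OC(=O)[C@]2(C)CO2)OC1=O | target

**Step count.** Total: 21 steps. Longest linear sequence: 20 steps (steps 1–16 and 18–21, from but-3-yn-1-ol); step 17 is a one-step side branch.

**Steps most likely to fail**

Step 16. The addition to the aldehyde may show low or reversed facial selectivity, because the chelate model is untested in this ring system. The fallback sets out from 23: if the closure delivers mainly the 8R alcohol F6, this epimer is esterified with acid 27 under Mitsunobu conditions (PPh3, DIAD, toluene, 0 °C), which inverts C8, and the route is rejoined at 28.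

Step 19. The allylic C8 acyloxy group may ionise from the electron-rich silyloxyfuran, or bromine may enter at C11 instead of C6. The fallback sets out from 28 and uses oxygenation followed by dehydration. DBU-catalysed autoxidation (O2, THF) gives the C6 hydroperoxide F7, which P(OEt)3 reduces in the same flask to the 5-hydroxybutenolide F8. MsCl/Et3N dehydrates this lactol to the ylidene butenolide with free C10 hydroxyl F9. HF·pyridine then removes the TBDPS group and the route is rejoined at 32.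

Step 9. Hydrogen transfer may reach the primary radical before ring closure, or facial selectivity at the fully substituted acceptor carbon may be low. The fallback forms the O–C4 bond by a reversible polar closure and sets out from 10. Silylation (TESCl, imidazole, DMF) gives the triethylsilyl ether of 10 F1. Magnesium insertion gives the Grignard reagent F2, which adds syn across ethyl but-2-ynoate 11 under CuBr·SMe2 catalysis at −78 °C to give the E-enoate F3. TBAF frees the C1 alkoxide, which passes through the hydroxy enoate F4 and closes onto C4 by oxa-Michael addition to give 14 together with the C4 epimer of 14 F5. F5 is returned to the equilibrium with KOtBu, and the route is rejoined at 14.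

**Further compounds**
F1 | step 9 | triethyl{(1S)-3-chloro-1-[(2R,4R)-2-(4-methoxyphenyl)-4-methyl-1,3-dioxan-4-yl]propoxy}silane | ClCC[C@H](O[Si](CC)(CC)CC)[C@@]1(C)CCO[C@@H](c2ccc(OC)cc2)O1
F2 | step 9 | Grignard reagent of F1 (chloromagnesium at C3) | Cl[Mg]CC[C@H](O[Si](CC)(CC)CC)[C@@]1(C)CCO[C@@H](c2ccc(OC)cc2)O1
F3 | step 9 | ethyl (2E,6S)-3-methyl-6-[(2R,4R)-2-(4-methoxyphenyl)-4-methyl-1,3-dioxan-4-yl]-6-(triethylsilyloxy)hex-2-enoate | CCOC(=O)/C=C(\C)CC[C@H](O[Si](CC)(CC)CC)[C@@]1(C)CCO[C@@H](c2ccc(OC)cc2)O1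
F4 | step 9 | ethyl (2E,6S)-6-hydroxy-3-methyl-6-[(2R,4R)-2-(4-methoxyphenyl)-4-methyl-1,3-dioxan-4-yl]hex-2-enoate | CCOC(=O)/C=C(\C)CC[C@H](O)[C@@]1(C)CCO[C@@H](c2ccc(OC)cc2)O1
F5 | step 9 | C4 epimer of 14: ethyl 2-{(2S,5S)-5-[(2R,4R)-2-(4-methoxyphenyl)-4-methyl-1,3-dioxan-4-yl]-2-methyloxolan-2-yl}acetate | CCOC(=O)C[C@]1(C)CC[C@H](O1)[C@@]2(C)CCO[C@@H](c3ccc(OC)cc3)O2
F6 | step 16 | 8R epimer of 24 | CC(C)(C)[Si](c1ccccc1)(c1ccccc1)OCC1=C2C(C[C@@]3(C)CC[C@H](O3)[C@](C)(O)C[C@H]2O)OC1=O
F7 | step 19 | C6 hydroperoxide of 28 | CC(C)(C)[Si](c1ccccc1)(c1ccccc1)OCC1=C2C(OO)(C[C@@]3(C)CC[C@H](O3)[C@](C)(O)C[C@@H]2OC(=O)[C@]2(C)CO2)OC1=O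
F8 | step 19 | 5-hydroxybutenolide (C6 lactol) of 28 | CC(C)(C)[Si](c1ccccc1)(c1ccccc1)OCC1=C2C(O)(C[C@@]3(C)CC[C@H](O3)[C@](C)(O)C[C@@H]2OC(=O)[C@]2(C)CO2)OC1=O
F9 | step 19 | 5E-ylidene butenolide with free C10 hydroxyl and C13 O-TBDPS | CC(C)(C)[Si](c1ccccc1)(c1ccccc1)OCC1=C2/C(=C\[C@@]3(C)CC[C@H](O3)[C@](C)(O)C[C@@H]2OC(=O)[C@]2(C)CO2)OC1=O
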